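**Plan**

1. The target is read as an all-cis oxane (locants used below: O1, C2 aryl, C3 cinnamyl, C4, C5, C6; C10 = carbinol carbon on C5; C7–C8=C9 = side chain on C3). Retrosynthetic cuts, in order: aryl–C10 and the C5–H/C10–O pair (back to an exocyclic C5=CH2), the ring bond C3–C4, the ether bond O1–C6, and the two aryl–carbonyl bonds of a trans-cyclopropane-1,2-dicarbonyl core.
2. Enabling feature: C3 bears CH2–CH=CH–Ar, so C3 is homoallylic to the benzylic alkene carbon C9. C3–C7–C8=C9 is the opened form of an aryl cyclopropylcarbinyl cation, so a cyclopropane (C3, C7, C8) can store the C3 stereocentre and the E-alkene, and its strain can drive the C3–C4 bond.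
3. Forward: the cyclopropane is bought; diacid → bis-Weinreb amide → diaryl diketone → twofold-symmetric diol → mono-ether with a 2-(silylmethyl)allyl unit → acetate → cyclopropane opened and oxane ring closed in one step (C3–C4) → exocyclic alkene converted into the C5–CH(OH)Ar unit → desilylation.
4. Stereochemistry: C2 from a CBS reduction; C3 by inversion at the cyclopropane carbon in the ring closure (2,3-cis), with both epimers of the leaving benzylic carbon converging; C5 by hydroboration anti to the axial C3 chain; C10 by a second CBS reduction.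
5. Ar = 4-(triisopropylsilyloxy)phenyl until the last step.

Key step: step 6

Assumption: (1R,2R)-cyclopropane-1,2-dicarboxylic acid is taken as a purchasable single enantiomer (otherwise by classical resolution of the cheap racemic trans diacid).

**Route**

Step 1
Reactants: 1 (1R,2R)-cyclopropane-1,2-dicarboxylic acid
Product: 3 (1R,2R)-N,N'-dimethoxy-N,N'-dimethylcyclopropane-1,2-dicarboxamide, via diacid dichloride 2 (not isolated)
Conditions: (COCl)2, DMF (cat.), CH2Cl2, 0 °C → rt; then MeNHOMe·HCl, Et3N, CH2Cl2, 0 °C → rt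
Reagents that add atoms: oxalyl chloride, ClC(=O)C(Cl)=O (chlorine of 2); N,O-dimethylhydroxylamine hydrochloride, CNOC.Cl
Why: Acid chloride formation followed by amidation (Weinreb amide synthesis); the trans diacid cannot close to an anhydride and the cyclopropane stereocentres are not enolised under these conditions.

Step 2
Reactants: 3 bis-Weinreb amide; 4 (4-bromophenoxy)triisopropylsilane
Product: 6 [(1R,2R)-cyclopropane-1,2-diyl]bis{[4-(triisopropylsilyloxy)phenyl]methanone}, via aryl Grignard reagent 5 (not isolated)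
Conditions: 4 (2.5 equiv), Mg, THF, rt; then 3, THF, 0 °C; then 1 M HCl, 0 °C
Reagents that add atoms: magnesium, [Mg] (metal of 5)
Why: Weinreb ketone synthesis: the magnesium chelate of the tetrahedral adduct survives until the acidic quench, so each amide takes up one aryl group only, and the trans-diacylcyclopropane keeps its configuration.

Step 3
Reactants: 6 diketone
Product: 7 (R,R)-[(1R,2R)-cyclopropane-1,2-diyl]bis{[4-(triisopropylsilyloxy)phenyl]methanol}
Conditions: (S)-2-methyl-CBS-oxazaborolidine (0.3 equiv), BH3·SMe2, THF, −20 °C; then MeOH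
Reagents that add atoms: none
Why: Corey–Bakshi–Shibata reduction: the (S)-oxazaborolidine should give the (R)-carbinol at each aryl ketone under reagent control (aryl as the large group, as for acetophenone), and in the double reduction of a twofold-symmetric diketone the minor mixed diastereomer carries away most of the stereochemical error.

Step 4
Reactants: 7 diol; 8 [2-(chloromethyl)allyl]trimethylsilane
Product: 9 (R)-[(1R,2R)-2-{(R)-[4-(triisopropylsilyloxy)phenyl]({2-[(trimethylsilyl)methyl]allyl}oxy)methyl}cyclopropyl][4-(triisopropylsilyloxy)phenyl]methanol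
Conditions: NaH (1.0 equiv), THF, 0 °C; then 8, Bu4NI (cat.), 0 → 40 °C
Reagents that add atoms: none
Why: Williamson ether synthesis with one equivalent of base: the two hydroxyl groups are homotopic, so only one mono-ether can form (SN2 and SN2′ attack on 8 give the same product); bis-ether and unreacted diol are separated and the diol is recycled.

Step 5
Reactants: 9 mono-ether
Product: 10 (R)-[(1R,2R)-2-{(R)-[4-(triisopropylsilyloxy)phenyl]({2-[(trimethylsilyl)methyl]allyl}oxy)methyl}cyclopropyl][4-(triisopropylsilyloxy)phenyl]methyl acetate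
Conditions: Ac2O, Et3N, DMAP (cat.), CH2Cl2, 0 °C; used without delay
Reagents that add atoms: acetic anhydride, CC(=O)OC(C)=O
Why: DMAP-catalysed acetylation turns the remaining carbinol into a leaving group that ionises far more easily than the benzylic ether; the configuration of this carbon no longer matters.

Step 6
Reactants: 10 acetate
Product: 11 (2R,3S)-5-methylidene-2-[4-(triisopropylsilyloxy)phenyl]-3-{(E)-3-[4-(triisopropylsilyloxy)phenyl]prop-2-enyl}oxane
Conditions: TMSOTf (0.2 equiv), 2,6-di-tert-butyl-4-methylpyridine (0.3 equiv), CH2Cl2 (0.005 M), −78 °C; then Et3N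
Reagents that add atoms: none
Why: Proposed new method: TMSOTf should ionise the benzylic acetate to an aryl-stabilised cyclopropylcarbinyl cation in its bisected conformation, after which the tethered allylsilane attacks cyclopropane carbon C3 from the side opposite the breaking C3–C8 bond (SN2-like at carbon, SE2′ at the silane) while that bond becomes the styrene double bond, and the β-silyl cation gives up Me3Si to acetate to leave the exocyclic methylene. The closest known reaction types are the Julia–Johnson cyclopropylcarbinyl-to-homoallyl rearrangement with stereoinvertive capture at the ring carbon, the Lewis-acid homoallylation of carbon nucleophiles by aryl cyclopropyl carbinols, and the intramolecular Hosomi–Sakurai cyclisation; their union in a ring closure by a tethered allylsilane is what is new. The oxane ring closes in a 6-exo-tet mode, the cleaved cyclopropane bond lying outside the new ring. C3 is set by inversion at the (R)-configured cyclopropane carbon, which together with (R)-C2 from step 3 gives the 2,3-cis oxane; the alkene should be E because the aryl group sits away from the ring in the bisected cation, and both epimers at the acetate carbon give the same cation. The step needs ionisation at the acetate and not at the benzylic ether (the ester is the far better leaving group at −78 °C), attack at C3 and not at the cyclopropane CH2 or the cationic carbon (six- against seven- and eight-membered rings, and the trans-cyclopropane holds the tether away from the cationic carbon), and no protodesilylation or alkene migration (hindered pyridine base, high dilution).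

Step 7
Reactants: 11 methylidene oxane
Product: 13 {(2R,3S,5S)-2-Ar-3-[(E)-3-Ar-prop-2-enyl]oxan-5-yl}methanol (all three ring substituents cis), via B-alkyl-9-BBN adduct 12 (not isolated)
Conditions: 9-BBN (1.2 equiv), THF, 0 °C → rt; then 30% H2O2, pH 7 phosphate buffer, 0 °C → rt
Reagents that add atoms: 9-borabicyclo[3.3.1]nonane, [BH]1C2CCCC1CCC2 (boron framework of 12); hydrogen peroxide, OO
Why: Brown hydroboration–oxidation: 9-BBN should add only to the 1,1-disubstituted exocyclic alkene (boron on CH2) and not to the internal styrene, and hydrogen should be delivered to C5 from the face away from the C3 side chain (axial in the favoured chair with equatorial aryl), so that the new CH2OH group comes out cis to both ring substituents.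

Step 8
Reactants: 13 primary alcohol
Product: 14 (2R,3S,5R)-2-Ar-3-[(E)-3-Ar-prop-2-enyl]oxane-5-carbaldehyde
Conditions: Dess–Martin periodinane, CH2Cl2, 0 °C → rt; used crude
Reagents that add atoms: none
Why: Dess–Martin oxidation stops at the aldehyde under near-neutral conditions, which should spare the α-stereocentre C5, the silyl ethers and the alkene.

Step 9
Reactants: 14 aldehyde; 4 (4-bromophenoxy)triisopropylsilane
Product: 16 {(2R,3S,5R)-2-Ar-3-[(E)-3-Ar-prop-2-enyl]oxan-5-yl}(Ar)methanol as both epimers at the carbinol carbon, via aryllithium 15 (not isolated)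
Conditions: 4 (1.3 equiv), n-BuLi (1.25 equiv), THF, −78 °C; then 14, THF, −78 °C; then pH 7 buffer
Reagents that add atoms: n-butyllithium, CCCC[Li] (lithium of 15)
Why: Bromine–lithium exchange on the aryl bromide followed by 1,2-addition of the aryllithium to the aldehyde at −78 °C, which should be fast relative to enolisation; the configuration at the new carbinol carbon is not controlled here and need not be, because step 10 removes it.

Step 10
Reactants: 16 carbinol mixture
Product: 17 {(2R,3S,5R)-2-Ar-3-[(E)-3-Ar-prop-2-enyl]oxan-5-yl}(Ar)methanone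
Conditions: Dess–Martin periodinane, CH2Cl2, 0 °C → rt
Reagents that add atoms: none
Why: Dess–Martin oxidation of both carbinol epimers converges on one aryl ketone without base, so C5 should not be enolised.

Step 11
Reactants: 17 ketone
Product: 18 (R)-{(2R,3S,5R)-2-Ar-3-[(E)-3-Ar-prop-2-enyl]oxan-5-yl}(Ar)methanol
Conditions: 2-methyl-CBS-oxazaborolidine (0.5 equiv; enantiomer chosen for the required C10 configuration), catecholborane, toluene, −78 °C; then H2O
Reagents that add atoms: none
Why: Corey–Bakshi–Shibata reduction with catecholborane: the oxazaborolidine treats the aryl group as the large substituent and the chosen enantiomer should give the (R)-carbinol under reagent control, while at −78 °C neither hydroboration of the styrene nor enolisation at C5 should compete.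

Step 12
Reactants: 18 tris(silyl ether)
Product: 19 4-[(E)-3-{(2R,3S,5R)-5-[(R)-hydroxy(4-hydroxyphenyl)methyl]-2-(4-hydroxyphenyl)oxan-3-yl}prop-1-enyl]phenol (CNP0182155.1)
Conditions: TBAF (3.3 equiv), AcOH (3.3 equiv), THF, 0 °C
Reagents that add atoms: none
Why: Fluoride-induced cleavage of the three aryl silyl ethers; buffering with acetic acid keeps the phenols protonated so that no quinone methide should form from the benzylic alcohol or ether.

**Compound list**

1 | (1R,2R)-cyclopropane-1,2-dicarboxylic acid | OC(=O)[C@@H]1C[C@H]1C(=O)O | starting material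
2 | (1R,2R)-cyclopropane-1,2-dicarbonyl dichloride | ClC(=O)[C@@H]1C[C@H]1C(Cl)=O | intermediate
3 | (1R,2R)-N,N'-dimethoxy-N,N'-dimethylcyclopropane-1,2-dicarboxamide | CON(C)C(=O)[C@@H]1C[C@H]1C(=O)N(C)OC | intermediate
4 | (4-bromophenoxy)triisopropylsilane | Brc1ccc(O[Si](C(C)C)(C(C)C)C(C)C)cc1 | starting material
5 | [4-(triisopropylsilyloxy)phenyl]magnesium bromide | Br[Mg]c1ccc(O[Si](C(C)C)(C(C)C)C(C)C)cc1 | intermediate
6 | [(1R,2R)-cyclopropane-1,2-diyl]bis{[4-(triisopropylsilyloxy)phenyl]methanone} | O=C(c1ccc(O[Si](C(C)C)(C(C)C)C(C)C)cc1)[C@@H]2C[C@H]2C(=O)c3ccc(O[Si](C(C)C)(C(C)C)C(C)C)cc3 | intermediate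
7 | (R,R)-[(1R,2R)-cyclopropane-1,2-diyl]bis{[4-(triisopropylsilyloxy)phenyl]methanol} | O[C@@H](c1ccc(O[Si](C(C)C)(C(C)C)C(C)C)cc1)[C@@H]2C[C@H]2[C@@H](O)c3ccc(O[Si](C(C)C)(C(C)C)C(C)C)cc3 | intermediate
8 | [2-(chloromethyl)allyl]trimethylsilane | C[Si](C)(C)CC(=C)CCl | starting material
9 | (R)-[(1R,2R)-2-{(R)-[4-(triisopropylsilyloxy)phenyl]({2-[(trimethylsilyl)methyl]allyl}oxy)methyl}cyclopropyl][4-(triisopropylsilyloxy)phenyl]methanol | C[Si](C)(C)CC(=C)CO[C@@H](c1ccc(O[Si](C(C)C)(C(C)C)C(C)C)cc1)[C@@H]2C[C@H]2[C@@H](O)c3ccc(O[Si](C(C)C)(C(C)C)C(C)C)cc3 | intermediate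
10 | acetate of 9 at the free carbinol | C[Si](C)(C)CC(=C)CO[C@@H](c1ccc(O[Si](C(C)C)(C(C)C)C(C)C)cc1)[C@@H]2C[C@H]2[C@@H](OC(C)=O)c3ccc(O[Si](C(C)C)(C(C)C)C(C)C)cc3 | intermediate
11 | (2R,3S)-5-methylidene-2-Ar-3-[(E)-3-Ar-prop-2-enyl]oxane | CC(C)[Si](Oc1ccc(/C=C/C[C@H]2CC(=C)CO[C@H]2c3ccc(O[Si](C(C)C)(C(C)C)C(C)C)cc3)cc1)(C(C)C)C(C)C | intermediate
12 | 9-({(2R,3S,5R)-2-Ar-3-[(E)-3-Ar-prop-2-enyl]oxan-5-yl}methyl)-9-borabicyclo[3.3.1]nonane | CC(C)[Si](Oc1ccc(/C=C/C[C@H]2C[C@@H](CB4C5CCCC4CCC5)CO[C@H]2c3ccc(O[Si](C(C)C)(C(C)C)C(C)C)cc3)cc1)(C(C)C)C(C)C | intermediate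
13 | {(2R,3S,5S)-2-Ar-3-[(E)-3-Ar-prop-2-enyl]oxan-5-yl}methanol, all-cis | CC(C)[Si](Oc1ccc(/C=C/C[C@H]2C[C@@H](CO)CO[C@H]2c3ccc(O[Si](C(C)C)(C(C)C)C(C)C)cc3)cc1)(C(C)C)C(C)C | intermediate
14 | (2R,3S,5R)-2-Ar-3-[(E)-3-Ar-prop-2-enyl]oxane-5-carbaldehyde | CC(C)[Si](Oc1ccc(/C=C/C[C@H]2C[C@@H](C=O)CO[C@H]2c3ccc(O[Si](C(C)C)(C(C)C)C(C)C)cc3)cc1)(C(C)C)C(C)C | intermediate
15 | [4-(triisopropylsilyloxy)phenyl]lithium | [Li]c1ccc(O[Si](C(C)C)(C(C)C)C(C)C)cc1 | intermediate
16 | {(2R,3S,5R)-2-Ar-3-[(E)-3-Ar-prop-2-enyl]oxan-5-yl}(Ar)methanol, both carbinol epimers | CC(C)[Si](Oc1ccc(/C=C/C[C@H]2C[C@@H](C(O)c4ccc(O[Si](C(C)C)(C(C)C)C(C)C)cc4)CO[C@H]2c3ccc(O[Si](C(C)C)(C(C)C)C(C)C)cc3)cc1)(C(C)C)C(C)C | intermediate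
17 | {(2R,3S,5R)-2-Ar-3-[(E)-3-Ar-prop-2-enyl]oxan-5-yl}(Ar)methanone | CC(C)[Si](Oc1ccc(/C=C/C[C@H]2C[C@@H](C(=O)c4ccc(O[Si](C(C)C)(C(C)C)C(C)C)cc4)CO[C@H]2c3ccc(O[Si](C(C)C)(C(C)C)C(C)C)cc3)cc1)(C(C)C)C(C)C | intermediate
18 | (R)-{(2R,3S,5R)-2-Ar-3-[(E)-3-Ar-prop-2-enyl]oxan-5-yl}(Ar)methanol | CC(C)[Si](Oc1ccc(/C=C/C[C@H]2C[C@@H]([C@@H](O)c4ccc(O[Si](C(C)C)(C(C)C)C(C)C)cc4)CO[C@H]2c3ccc(O[Si](C(C)C)(C(C)C)C(C)C)cc3)cc1)(C(C)C)C(C)C | intermediate
19 | 4-[(E)-3-{(2R,3S,5R)-5-[(R)-hydroxy(4-hydroxyphenyl)methyl]-2-(4-hydroxyphenyl)oxan-3-yl}prop-1-enyl]phenol | Oc1ccc(/C=C/C[C@H]2C[C@@H]([C@@H](O)c3ccc(O)cc3)CO[C@H]2c2ccc(O)cc2)cc1 | target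

**Totals**

Total step count: 12. Longest linear sequence: 12 steps (1 → 19); compounds 4 and 8 are bought.

**Steps most likely to fail**

1. Step 6 (labelled step). What may go wrong: ionisation at the benzylic ether instead of the acetate, with loss of the tether or scrambling at C2; capture of the cation at the benzylic carbon or at the cyclopropane CH2; protodesilylation of the allylsilane; leakage through an open homoallyl cation that erodes the inversion at C3; acid-induced migration of the exocyclic alkene into the ring.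
Fallback with known chemistry, setting out from 7 and coming back at 11: diol 7 is mono-alkylated with ethyl 4-chloroacetoacetate (NaH, 2.2 equiv, THF, 0 °C → rt) to give ethyl 4-{(R)-[(1R,2R)-2-{(R)-hydroxy(Ar)methyl}cyclopropyl](Ar)methoxy}-3-oxobutanoate F1. The aryl cyclopropyl carbinol of F1 is ionised with Yb(OTf)3 (10 mol %, CH2Cl2/MeNO2, rt) and the enol of the tethered β-keto ester captures ring carbon C3, which is the reported homoallylic C-alkylation of 1,3-dicarbonyl compounds by aryl cyclopropyl carbinols run within one molecule. This gives ethyl (2R,3S)-5-oxo-2-Ar-3-[(E)-3-Ar-prop-2-enyl]oxane-4-carboxylate F2. Krapcho dealkoxycarbonylation (LiCl, wet DMSO, 130 °C) gives (2R,3S)-2-Ar-3-[(E)-3-Ar-prop-2-enyl]oxan-5-one F3, and Wittig methylenation (Ph3PCH3Br, KOtBu, THF, 0 °C) gives 11.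

2. Step 7. What may go wrong: poor facial discrimination in the delivery of hydrogen to C5, giving the C5 epimer alongside 13; competing hydroboration of the styrene.
Fallback, setting out from 11 and coming back at 17: the hydroboration product is carried on unseparated as 13 together with the C5 epimer of alcohol 13 F4. Steps 8–10 then give, by way of the C5 epimer of aldehyde 14 F5 and the C5 epimer of carbinol mixture 16 F6, ketone 17 together with the C5 epimer of ketone 17 F7. LDA (THF, −78 °C) converts both ketones into the same exocyclic lithium enolate of ketone 17 F8. Protonation at −78 °C with AcOH in THF from the face away from the axial C3 chain (Zimmerman-type kinetic protonation, which gives the less stable epimer) should return all-cis 17.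

3. Step 11. What may go wrong: incomplete reagent control with the α-branched aryl ketone against the resident C5 centre; epimerisation at C5 by enolisation of the aldehyde or ketone on the way (steps 9–10).
Fallback, setting out from 14 and coming back at 18: the aryl group is added to aldehyde 14 under catalyst control, so that no ketone is made. Boron–zinc exchange between 4-(triisopropylsilyloxy)phenylboronic acid and Et2Zn (toluene, 60 °C) gives ethyl[4-(triisopropylsilyloxy)phenyl]zinc F9. F9 adds to 14 in the presence of (2S)-(−)-3-exo-morpholinoisoborneol (10 mol %, toluene, 0 °C); by analogy with dialkylzinc additions this ligand should deliver the aryl group to the Si face and give 18 directly.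

**Further compounds**

F1 | step 6 | ethyl 4-{(R)-[(1R,2R)-2-{(R)-hydroxy(Ar)methyl}cyclopropyl](Ar)methoxy}-3-oxobutanoate | CCOC(=O)CC(=O)CO[C@@H](c1ccc(O[Si](C(C)C)(C(C)C)C(C)C)cc1)[C@@H]2C[C@H]2[C@@H](O)c3ccc(O[Si](C(C)C)(C(C)C)C(C)C)cc3
F2 | step 6 | ethyl (2R,3S)-5-oxo-2-Ar-3-[(E)-3-Ar-prop-2-enyl]oxane-4-carboxylate (C4 epimers) | CC(C)[Si](Oc1ccc(/C=C/C[C@H]2C(C(=O)OCC)C(=O)CO[C@H]2c3ccc(O[Si](C(C)C)(C(C)C)C(C)C)cc3)cc1)(C(C)C)C(C)C
F3 | step 6 | (2R,3S)-2-Ar-3-[(E)-3-Ar-prop-2-enyl]oxan-5-one | CC(C)[Si](Oc1ccc(/C=C/C[C@H]2CC(=O)CO[C@H]2c3ccc(O[Si](C(C)C)(C(C)C)C(C)C)cc3)cc1)(C(C)C)C(C)C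
F4 | step 7 | C5 epimer of alcohol 13 | CC(C)[Si](Oc1ccc(/C=C/C[C@H]2C[C@H](CO)CO[C@H]2c3ccc(O[Si](C(C)C)(C(C)C)C(C)C)cc3)cc1)(C(C)C)C(C)C
F5 | step 7 | C5 epimer of aldehyde 14 | CC(C)[Si](Oc1ccc(/C=C/C[C@H]2C[C@H](C=O)CO[C@H]2c3ccc(O[Si](C(C)C)(C(C)C)C(C)C)cc3)cc1)(C(C)C)C(C)C
F6 | step 7 | C5 epimer of carbinol mixture 16 | CC(C)[Si](Oc1ccc(/C=C/C[C@H]2C[C@H](C(O)c4ccc(O[Si](C(C)C)(C(C)C)C(C)C)cc4)CO[C@H]2c3ccc(O[Si](C(C)C)(C(C)C)C(C)C)cc3)cc1)(C(C)C)C(C)C
F7 | step 7 | C5 epimer of ketone 17 | CC(C)[Si](Oc1ccc(/C=C/C[C@H]2C[C@H](C(=O)c4ccc(O[Si](C(C)C)(C(C)C)C(C)C)cc4)CO[C@H]2c3ccc(O[Si](C(C)C)(C(C)C)C(C)C)cc3)cc1)(C(C)C)C(C)C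
F8 | step 7 | exocyclic lithium enolate of ketone 17 | CC(C)[Si](Oc1ccc(/C=C/C[C@H]2CC(=C(O[Li])c4ccc(O[Si](C(C)C)(C(C)C)C(C)C)cc4)CO[C@H]2c3ccc(O[Si](C(C)C)(C(C)C)C(C)C)cc3)cc1)(C(C)C)C(C)C
F9 | step 11 | ethyl[4-(triisopropylsilyloxy)phenyl]zinc | CC[Zn]c1ccc(O[Si](C(C)C)(C(C)C)C(C)C)cc1
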